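The synthesis rests on disconnecting the aldol unit of the ten-membered carbocycle – C1 carbinol, C2 methylene, C3 enone carbonyl, flanked by the C10 methyl carbinol – at the C2–C3 and C1–O bonds. An intramolecular nitrile oxide–alkene cycloaddition joins a C3 nitrile oxide to the C1=C2 vinyl group of an (S)-linalool-derived carbinol, closing the carbocycle and a bridging isoxazoline at once, fixing C1 and storing the β-hydroxy ketone in masked form. The precursor is a seco aldoxime: a cis-fused γ-lactone (C6, C7 set by a Barbier union) carrying the C4=C5 alkene with C3 held cis to C6, the C8 silyl ether, and the methylene lactone masked as a sulfone.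

Key step: step 16

Remark: (S)-(+)-linalool and (R)-2-methylbutanoic acid are assumed to be available in high enantiomeric purity; carbons are numbered as in the germacrane skeleton of the target (ring C1–C10, lactone carbonyl C12 on C11, exocyclic methylene C13, C10 methyl C14, C4 hydroxymethyl C15).

Step 1
Reactants: 1 (S)-(+)-linalool
Product: 2 (3S)-3,7-dimethyl-3-(triethylsilyloxy)octa-1,6-diene
Conditions: TESOTf, 2,6-lutidine, CH2Cl2, −78 → 0 °C
Reagents that add atoms: triethylsilyl trifluoromethanesulfonate CC[Si](CC)(CC)OS(=O)(=O)C(F)(F)F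
Why: Silyl triflate silylation caps the hindered tertiary alcohol without ionising it, so the C10 stereocentre of the chiral pool is carried on unchanged and cannot later form a lactol with the C7 aldehyde.

Step 2
Reactants: 2 (3S)-3,7-dimethyl-3-(triethylsilyloxy)octa-1,6-diene
Product: 4 (4S)-4-methyl-4-(triethylsilyloxy)hex-5-enal, via ozonide 3 (not isolated)
Conditions: O3 (1 equiv, Sudan Red 7B end point), CH2Cl2, −78 °C; then PPh3, −78 °C → rt
Reagents that add atoms: ozone [O-][O+]=O
Why: Chemoselective ozonolysis, in which the electron-rich trisubstituted alkene is consumed far faster than the hindered monosubstituted vinyl group, the dye marks the end point and phosphine reduction of the ozonide releases the C7 aldehyde.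

Step 3
Reactants: 4 (4S)-4-methyl-4-(triethylsilyloxy)hex-5-enal
Product: 6 (2R,4S)-4-methyl-2-(N-phenylaminooxy)-4-(triethylsilyloxy)hex-5-en-1-ol, via aminoxy aldehyde 5 (not isolated)
Conditions: L-proline (20 mol%), PhNO, DMSO, rt; then NaBH4, EtOH, 0 °C
Reagents that add atoms: nitrosobenzene O=Nc1ccccc1
Why: Organocatalytic α-aminoxylation, in which the L-proline enamine is attacked by the oxygen of nitrosobenzene on the face directed by the carboxylic acid, which for linear aldehydes gives the (R)-α-oxygenated product (the 8R centre), and immediate borohydride reduction prevents epimerisation.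

Step 4
Reactants: 6 (2R,4S)-4-methyl-2-(N-phenylaminooxy)-4-(triethylsilyloxy)hex-5-en-1-ol
Product: 7 (2R,4S)-4-methyl-4-(triethylsilyloxy)hex-5-ene-1,2-diol
Conditions: Zn dust, AcOH/EtOH, rt
Reagents that add atoms: none
Why: Reductive N–O bond cleavage by zinc in acetic acid frees the secondary alcohol and spares the vinyl group, the tertiary silyl ether and both stereocentres.

Step 5
Reactants: 7 (2R,4S)-4-methyl-4-(triethylsilyloxy)hex-5-ene-1,2-diol
Product: 9 (2R,4S)-2-(tert-butyldimethylsilyloxy)-4-methyl-1,4-bis(triethylsilyloxy)hex-5-ene, via primary TES ether 8 (not isolated)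
Conditions: TESCl (1.05 equiv), Et3N, DMAP (cat.), CH2Cl2, −78 °C; then TBSOTf, −78 → 0 °C
Reagents that add atoms: chlorotriethylsilane CC[Si](Cl)(CC)CC; tert-butyldimethylsilyl trifluoromethanesulfonate CC(C)(C)[Si](C)(C)OS(=O)(=O)C(F)(F)F
Why: Sequential silylation in one flask uses the much higher rate of the primary hydroxyl toward the silyl chloride at low temperature, after which the silyl triflate caps the secondary C8 hydroxyl with the more robust TBS group.

Step 6
Reactants: 9 (2R,4S)-2-(tert-butyldimethylsilyloxy)-4-methyl-1,4-bis(triethylsilyloxy)hex-5-ene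
Product: 10 (2R,4S)-2-(tert-butyldimethylsilyloxy)-4-methyl-4-(triethylsilyloxy)hex-5-enal
Conditions: (COCl)2, DMSO, CH2Cl2, −78 → −40 °C; then Et3N, −78 → 0 °C
Reagents that add atoms: none
Why: Swern oxidation applied directly to the silyl ether, since activated DMSO cleaves and oxidises primary triethylsilyl ethers while secondary TBS and tertiary TES ethers are inert, and the low temperature protects the α-silyloxy aldehyde from epimerisation.

Step 7
Reactants: 10 (2R,4S)-2-(tert-butyldimethylsilyloxy)-4-methyl-4-(triethylsilyloxy)hex-5-enal; 11 methyl acrylate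
Product: 12 methyl (4R,6S)-4-(tert-butyldimethylsilyloxy)-3-hydroxy-6-methyl-2-methylidene-6-(triethylsilyloxy)oct-7-enoate (both C3 epimers)
Conditions: DABCO, neat methyl acrylate (excess), MeOH (cat.), rt
Reagents that add atoms: none
Why: Morita–Baylis–Hillman reaction of an inductively activated α-silyloxy aldehyde, which attaches C11–C13 to C7; the new carbinol centre is not controlled and is erased in step 8.

Step 8
Reactants: 12 methyl (4R,6S)-4-(tert-butyldimethylsilyloxy)-3-hydroxy-6-methyl-2-methylidene-6-(triethylsilyloxy)oct-7-enoate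
Product: 13 methyl (2Z,4R,6S)-2-(bromomethyl)-4-(tert-butyldimethylsilyloxy)-6-methyl-6-(triethylsilyloxy)octa-2,7-dienoate
Conditions: NBS, Me2S, CH2Cl2, 0 °C → rt
Reagents that add atoms: N-bromosuccinimide O=C1CCC(=O)N1Br
Why: Bromodimethylsulfonium activation of the allylic alcohol followed by SN2′ delivery of bromide with allylic transposition gives the conjugated, thermodynamically preferred trisubstituted alkene with C8 trans to the ester, under near-neutral conditions that the silyl ethers tolerate.

Step 9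
Reactants: 14 1,3-dihydroxyacetone (used as its dimer); 15 ethyl (triphenylphosphoranylidene)acetate
Product: 17 4-(hydroxymethyl)furan-2(5H)-one, via Wittig ester 16 (not isolated)
Conditions: CH2Cl2/MeOH, rt
Reagents that add atoms: none
Why: Wittig olefination of the ketone gives an enoate in which one of the two equivalent hydroxymethyl groups is necessarily cis to the ester and lactonises spontaneously, so the ring locks C3 cis to C6 across the future C4=C5 bond.

Step 10
Reactants: 17 4-(hydroxymethyl)furan-2(5H)-one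
Product: 18 4-[(tert-butyldiphenylsilyloxy)methyl]furan-2(5H)-one
Conditions: TBDPSCl, imidazole, DMF, 0 °C → rt
Reagents that add atoms: tert-butyl(chloro)diphenylsilane CC(C)(C)[Si](Cl)(c1ccccc1)c1ccccc1
Why: Standard silylation of the primary C15 alcohol with an acid-stable group that survives every later step up to the last one.

Step 11
Reactants: 18 4-[(tert-butyldiphenylsilyloxy)methyl]furan-2(5H)-one
Product: 19 4-[(tert-butyldiphenylsilyloxy)methyl]-2,5-dihydrofuran-2-ol (anomer mixture, used crude)
Conditions: iBu2AlH (1.1 equiv), CH2Cl2, −78 °C; aq. KNaC4H4O6 work-up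
Reagents that add atoms: none
Why: Partial reduction of the lactone stops at the aluminium hemiacetal at low temperature, and neutral tartrate work-up avoids acid-induced dehydration of the lactol to a furan.

Step 12
Reactants: 13 methyl (2Z,4R,6S)-2-(bromomethyl)-4-(tert-butyldimethylsilyloxy)-6-methyl-6-(triethylsilyloxy)octa-2,7-dienoate; 19 4-[(tert-butyldiphenylsilyloxy)methyl]-2,5-dihydrofuran-2-ol
Product: 21 cis-α-methylene-γ-lactone (6S,7S,8R,10S; 4E; C3–OH free; C15–OTBDPS; C8–OTBS; C10–OTES; C1=C2 vinyl), via open hydroxy ester 20 (not isolated)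
Conditions: indium powder, THF/H2O (4:1), rt; then PPTS (cat.), CH2Cl2, rt
Reagents that add atoms: none
Why: Barbier allylation in which the allylindium from 13 adds through its γ-carbon C7 to the hydroxy-enal tautomer of 19 in a closed chair transition state; C8, being cis to the metal-bearing CH2, gives the syn C6/C7 adduct and hence the cis-lactone on acid-catalysed lactonisation, while the face of C7 is set by C8, whose hydrogen eclipses the alkene to relieve A(1,3) strain so that the aldehyde approaches anti to the C9 chain.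

Step 13
Reactants: 21 cis-α-methylene-γ-lactone
Product: 22 phenylsulfonylmethyl lactone (6S,7S,8R,10S; 4E; C11 epimers; C3–OH free)
Conditions: PhSO2Na, AcOH, DMF, rt
Reagents that add atoms: sodium benzenesulfinate [Na+].[O-]S(=O)c1ccccc1
Why: Sulfa-Michael addition of benzenesulfinic acid masks the methylene lactone, the only competing dipolarophile and acceptor for hydroxylamine; C11 forms as an epimer mixture that is erased in step 18.

Step 14
Reactants: 22 phenylsulfonylmethyl lactone
Product: 23 C3 enal (6S,7S,8R,10S; 4Z; CHO cis to C6)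
Conditions: MnO2 (activated, excess), CH2Cl2, rt
Reagents that add atoms: none
Why: MnO2 oxidises the primary allylic alcohol, the only free hydroxyl, under neutral heterogeneous conditions that preserve the alkene geometry.

Step 15
Reactants: 23 C3 enal
Product: 24 seco C3 aldoxime (6S,7S,8R,10S; 4E; oxime geometry not assigned)
Conditions: NH2OH·HCl, pyridine, EtOH, 0 °C
Reagents that add atoms: hydroxylamine hydrochloride NO.Cl
Why: Buffered oxime condensation at the aldehyde is much faster than conjugate addition or attack on the lactone, so the cis C3/C6 relationship is retained.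

Step 16
Reactants: 24 seco C3 aldoxime
Product: 27 isoxazoline-bridged germacranolide (1R,6S,7S,8R,10S; 4E; sulfone-masked; all three silyl ethers intact), via hydroximoyl chloride 25 (not isolated), via nitrile oxide 26 (not isolated)
Conditions: NCS, DMF, 0 °C → rt; then syringe-pump addition (about 20 h) to NaHCO3 (excess) in EtOAc at 45 °C, final concentration about 1 mM
Reagents that add atoms: none
Why: NCS chlorinates the aldoxime to hydroximoyl chloride 25, and slow dehydrochlorination by solid NaHCO3 at high dilution releases the conjugated, α-branched nitrile oxide 26, which adds to the C1=C2 vinyl group in a concerted [3+2] cycloaddition. The closest known reaction type is the intramolecular nitrile oxide–alkene cycloaddition used to close isoxazoline-bridged carbocycles, here at the lower end of the ring sizes for which it is established. The ten-membered carbocycle closes in the bridged mode by C3–C2 bond formation at the terminal alkene carbon, and the isoxazoline closes in the same event by O–C1 bond formation. The only new stereocentre, C1, is controlled by the adjacent C10 centre: with the C10 silyloxy group inside, the ring chain C9 anti to the forming C1–O bond and the methyl group outside, the dipole should add to the vinyl face that gives 1R. The step needs C3-to-C2 regiochemistry, which the monosubstituted alkene next to quaternary C10 secures, chemoselectivity, which the sulfone mask on the methylene lactone secures, and cyclisation over dimerisation, which is favoured by high dilution, the hindered dipole and the two turn elements (cis-lactone and cis C3/C6 on C4=C5).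

Step 17
Reactants: 27 isoxazoline-bridged germacranolide
Product: 28 C8,C10-diol (1R,6S,7R,8R,10S; 4E; C15–OTBDPS and sulfone retained)
Conditions: TsOH·H2O, MeOH/CH2Cl2, 0 °C → rt
Reagents that add atoms: none
Why: Acid-catalysed methanolysis removes the secondary TBS and tertiary TES ethers, whereas the primary TBDPS ether is orders of magnitude more stable to protic acid and the isoxazoline, lactone and sulfone are inert.

Step 18
Reactants: 28 C8,C10-diol; 29 (R)-2-methylbutanoic acid
Product: 31 C8 (R)-2-methylbutanoate methylene lactone (1R,6S,7R,8R,10S; 4E; isoxazoline and C15–OTBDPS intact; C10–OH free), via ester sulfone 30 (not isolated)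
Conditions: DCC, DMAP, CH2Cl2, 0 °C → rt; then DBU, 0 °C
Reagents that add atoms: none
Why: Steglich esterification acylates only the secondary C8 hydroxyl, the tertiary C10 hydroxyl being inert, and DBU then expels benzenesulfinate by E1cB elimination to regenerate the exocyclic methylene; the ester stereocentre comes from acid 29, and the free C8 alcohol is never exposed to strong base, which avoids lactone migration.

Step 19
Reactants: 31 C8 (R)-2-methylbutanoate methylene lactone
Product: 33 β-hydroxy enone C15-TBDPS ether (1R,6S,7R,8R,10S; 4Z), via hydroxy imine 32 (not isolated)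
Conditions: Mo(CO)6, MeCN/H2O (10:1), 75 °C
Reagents that add atoms: water O
Why: Mo(CO)6-mediated reductive N–O cleavage gives the β-hydroxy imine, which water hydrolyses to the C3 ketone; the reagent tolerates the conjugated alkene, the methylene lactone and the esters, and C1 keeps its configuration.

Step 20
Reactants: 33 β-hydroxy enone C15-TBDPS ether
Product: 34 target CNP0263726.1
Conditions: HF·pyridine, pyridine/THF, 0 °C → rt
Reagents that add atoms: none
Why: Fluoride-driven desilylation of the primary allylic TBDPS ether under buffered, weakly acidic conditions avoids the retro-aldol, dehydration and acyl migration that basic fluoride could cause.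

Compound list
1 | (S)-(+)-linalool, (3S)-3,7-dimethylocta-1,6-dien-3-ol | C=C[C@@](C)(O)CCC=C(C)C | starting material
2 | (3S)-3,7-dimethyl-3-(triethylsilyloxy)octa-1,6-diene | C=C[C@@](C)(O[Si](CC)(CC)CC)CCC=C(C)C | intermediate
3 | 3,3-dimethyl-5-[(3S)-3-methyl-3-(triethylsilyloxy)pent-4-enyl]-1,2,4-trioxolane (ozonide, not isolated) | C=C[C@@](C)(O[Si](CC)(CC)CC)CCC1OOC(C)(C)O1 | intermediate
4 | (4S)-4-methyl-4-(triethylsilyloxy)hex-5-enal | C=C[C@@](C)(O[Si](CC)(CC)CC)CCC=O | intermediate
5 | (2R,4S)-4-methyl-2-(N-phenylaminooxy)-4-(triethylsilyloxy)hex-5-enal (not isolated) | C=C[C@@](C)(O[Si](CC)(CC)CC)C[C@@H](ONc1ccccc1)C=O | intermediate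
6 | (2R,4S)-4-methyl-2-(N-phenylaminooxy)-4-(triethylsilyloxy)hex-5-en-1-ol | C=C[C@@](C)(O[Si](CC)(CC)CC)C[C@@H](ONc1ccccc1)CO | intermediate
7 | (2R,4S)-4-methyl-4-(triethylsilyloxy)hex-5-ene-1,2-diol | C=C[C@@](C)(O[Si](CC)(CC)CC)C[C@@H](O)CO | intermediate
8 | (2R,4S)-4-methyl-1,4-bis(triethylsilyloxy)hex-5-en-2-ol (not isolated) | C=C[C@@](C)(O[Si](CC)(CC)CC)C[C@@H](O)CO[Si](CC)(CC)CC | intermediate
9 | (2R,4S)-2-(tert-butyldimethylsilyloxy)-4-methyl-1,4-bis(triethylsilyloxy)hex-5-ene | C=C[C@@](C)(O[Si](CC)(CC)CC)C[C@@H](O[Si](C)(C)C(C)(C)C)CO[Si](CC)(CC)CC | intermediate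
10 | (2R,4S)-2-(tert-butyldimethylsilyloxy)-4-methyl-4-(triethylsilyloxy)hex-5-enal | C=C[C@@](C)(O[Si](CC)(CC)CC)C[C@@H](O[Si](C)(C)C(C)(C)C)C=O | intermediate
11 | methyl acrylate | C=CC(=O)OC | starting material
12 | methyl (4R,6S)-4-(tert-butyldimethylsilyloxy)-3-hydroxy-6-methyl-2-methylidene-6-(triethylsilyloxy)oct-7-enoate (C3 epimers) | C=C[C@@](C)(O[Si](CC)(CC)CC)C[C@@H](O[Si](C)(C)C(C)(C)C)C(O)C(=C)C(=O)OC | intermediate
13 | methyl (2Z,4R,6S)-2-(bromomethyl)-4-(tert-butyldimethylsilyloxy)-6-methyl-6-(triethylsilyloxy)octa-2,7-dienoate | C=C[C@@](C)(O[Si](CC)(CC)CC)C[C@@H](O[Si](C)(C)C(C)(C)C)/C=C(\CBr)C(=O)OC | intermediate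
14 | 1,3-dihydroxyacetone (supplied as its dimer) | O=C(CO)CO | starting material
15 | ethyl (triphenylphosphoranylidene)acetate | CCOC(=O)C=P(c1ccccc1)(c1ccccc1)c1ccccc1 | starting material
16 | ethyl 4-hydroxy-3-(hydroxymethyl)but-2-enoate (not isolated) | CCOC(=O)C=C(CO)CO | intermediate
17 | 4-(hydroxymethyl)furan-2(5H)-one | O=C1C=C(CO)CO1 | intermediate
18 | 4-[(tert-butyldiphenylsilyloxy)methyl]furan-2(5H)-one | O=C1C=C(CO[Si](c2ccccc2)(c2ccccc2)C(C)(C)C)CO1 | intermediate
19 | 4-[(tert-butyldiphenylsilyloxy)methyl]-2,5-dihydrofuran-2-ol (anomer mixture) | OC1OCC(CO[Si](c2ccccc2)(c2ccccc2)C(C)(C)C)=C1 | intermediate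
20 | methyl (3S,4R,6S)-4-(tert-butyldimethylsilyloxy)-3-[(1S,2E)-3-[(tert-butyldiphenylsilyloxy)methyl]-1,4-dihydroxybut-2-enyl]-6-methyl-2-methylidene-6-(triethylsilyloxy)oct-7-enoate (not isolated) | C=C(C(=O)OC)[C@@H]([C@@H](O)/C=C(/CO[Si](c1ccccc1)(c1ccccc1)C(C)(C)C)CO)[C@H](O[Si](C)(C)C(C)(C)C)C[C@](C)(O[Si](CC)(CC)CC)C=C | intermediate
21 | (4S,5S)-4-[(1R,3S)-1-(tert-butyldimethylsilyloxy)-3-methyl-3-(triethylsilyloxy)pent-4-enyl]-5-[(1E)-2-[(tert-butyldiphenylsilyloxy)methyl]-3-hydroxyprop-1-enyl]-3-methylidenedihydrofuran-2(3H)-one | C=C1C(=O)O[C@@H](/C=C(/CO[Si](c2ccccc2)(c2ccccc2)C(C)(C)C)CO)[C@H]1[C@H](O[Si](C)(C)C(C)(C)C)C[C@](C)(O[Si](CC)(CC)CC)C=C | intermediate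
22 | sulfinate adduct of 21: (4S,5S)-lactone with 3-[(phenylsulfonyl)methyl] in place of 3-methylidene (C3 epimers of the lactone, i.e. C11), C3–OH of the side chain free | O=S(=O)(c1ccccc1)CC1C(=O)O[C@@H](/C=C(/CO[Si](c2ccccc2)(c2ccccc2)C(C)(C)C)CO)[C@H]1[C@H](O[Si](C)(C)C(C)(C)C)C[C@](C)(O[Si](CC)(CC)CC)C=C | intermediate
23 | enal of 22: side chain (1Z)-2-[(tert-butyldiphenylsilyloxy)methyl]-3-oxoprop-1-enyl, aldehyde C3 cis to C6 | O=S(=O)(c1ccccc1)CC1C(=O)O[C@@H](/C=C(/CO[Si](c2ccccc2)(c2ccccc2)C(C)(C)C)C=O)[C@H]1[C@H](O[Si](C)(C)C(C)(C)C)C[C@](C)(O[Si](CC)(CC)CC)C=C | intermediate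
24 | seco aldoxime: oxime of 23 at C3 (4E; oxime geometry not assigned) | O=S(=O)(c1ccccc1)CC1C(=O)O[C@@H](/C=C(/CO[Si](c2ccccc2)(c2ccccc2)C(C)(C)C)C=NO)[C@H]1[C@H](O[Si](C)(C)C(C)(C)C)C[C@](C)(O[Si](CC)(CC)CC)C=C | intermediate
25 | C3 hydroximoyl chloride of 24 (not isolated) | O=S(=O)(c1ccccc1)CC1C(=O)O[C@@H](/C=C(/CO[Si](c2ccccc2)(c2ccccc2)C(C)(C)C)C(Cl)=NO)[C@H]1[C@H](O[Si](C)(C)C(C)(C)C)C[C@](C)(O[Si](CC)(CC)CC)C=C | intermediate
26 | C3 nitrile oxide (not isolated) | O=S(=O)(c1ccccc1)CC1C(=O)O[C@@H](/C=C(/CO[Si](c2ccccc2)(c2ccccc2)C(C)(C)C)C#[N+][O-])[C@H]1[C@H](O[Si](C)(C)C(C)(C)C)C[C@](C)(O[Si](CC)(CC)CC)C=C | intermediate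
27 | isoxazoline-bridged germacranolide, (1R,6S,7S,8R,10S,4E): ten-membered carbocycle, C3=N–O–C1 bridge, cis-12,6-lactone with 11-(phenylsulfonylmethyl) (C11 epimers), 8-OTBS, 10-OTES, 15-OTBDPS | O=S(=O)(c1ccccc1)CC1C(=O)O[C@H]2/C=C(/CO[Si](c4ccccc4)(c4ccccc4)C(C)(C)C)C3=NO[C@H](C3)[C@@](C)(O[Si](CC)(CC)CC)C[C@@H](O[Si](C)(C)C(C)(C)C)[C@@H]12 | intermediate
28 | (1R,6S,7R,8R,10S,4E)-8,10-diol of 27 (15-OTBDPS and sulfone retained) | O=S(=O)(c1ccccc1)CC1C(=O)O[C@H]2/C=C(/CO[Si](c4ccccc4)(c4ccccc4)C(C)(C)C)C3=NO[C@H](C3)[C@@](C)(O)C[C@@H](O)[C@@H]12 | intermediate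
29 | (R)-2-methylbutanoic acid | CC[C@@H](C)C(=O)O | starting material
30 | 8-O-[(R)-2-methylbutanoyl] derivative of 28 (sulfone retained, not isolated) | O=S(=O)(c1ccccc1)CC1C(=O)O[C@H]2/C=C(/CO[Si](c4ccccc4)(c4ccccc4)C(C)(C)C)C3=NO[C@H](C3)[C@@](C)(O)C[C@@H](OC(=O)[C@H](C)CC)[C@@H]12 | intermediate
31 | (1R,6S,7R,8R,10S,4E)-isoxazoline-bridged α-methylene lactone, 8-O-[(R)-2-methylbutanoyl], 10-OH free, 15-OTBDPS | C=C1C(=O)O[C@H]2/C=C(/CO[Si](c4ccccc4)(c4ccccc4)C(C)(C)C)C3=NO[C@H](C3)[C@@](C)(O)C[C@@H](OC(=O)[C@H](C)CC)[C@@H]12 | intermediate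
32 | C3 imine, C1 carbinol from N–O cleavage of 31 (not isolated) | C=C1C(=O)O[C@H]2/C=C(/CO[Si](c3ccccc3)(c3ccccc3)C(C)(C)C)C(=N)C[C@@H](O)[C@@](C)(O)C[C@@H](OC(=O)[C@H](C)CC)[C@@H]12 | intermediate
33 | 15-O-TBDPS ether of the target, (1R,6S,7R,8R,10S,4Z) | C=C1C(=O)O[C@H]2/C=C(/CO[Si](c3ccccc3)(c3ccccc3)C(C)(C)C)C(=O)C[C@@H](O)[C@@](C)(O)C[C@@H](OC(=O)[C@H](C)CC)[C@@H]12 | intermediate
34 | CNP0263726.1, (1R,6S,7R,8R,10S,4Z)-1,10,15-trihydroxy-8-[(R)-2-methylbutanoyloxy]-3-oxogermacra-4,11(13)-dien-12,6-olide | C=C1C(=O)O[C@H]2/C=C(/CO)C(=O)C[C@@H](O)[C@@](C)(O)C[C@@H](OC(=O)[C@H](C)CC)[C@@H]12 | target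

Total step count: 20
Longest linear sequence: 17 steps (steps 1–8, then 12–20)

Steps most likely to fail

Step 16. Closure of the strained, bridged ten-membered ring may be slower than dimerisation or oligomerisation of the nitrile oxide, or the dipole may add to the wrong face of the vinyl group. The fallback inverts the order of the two fragment unions: the isoxazoline is made intermolecularly and the carbocycle is closed at C6–C7 by a macrocyclic Barbier allylation. It sets out from butenolide 18 and bromide 13. Reduction of 18 with excess iBu2AlH should give (2E)-2-[(tert-butyldiphenylsilyloxy)methyl]but-2-ene-1,4-diol F1, in which the two hydroxymethyl groups are cis. Silylation of the less hindered C6 hydroxyl (TESCl, imidazole, −78 °C) should give mono-TES ether F2, MnO2 should give the C3 enal F3, and NH2OH·HCl/pyridine its oxime F4. Chlorination with NCS and treatment with NaHCO3 in the presence of 13 should give the acyclic isoxazoline F5 at the vinyl group (C1 epimers to be separated). A Swern oxidation with iPr2NEt, which cleaves the primary TES ether, should give the C6 aldehyde F6. Indium powder in THF/H2O at high dilution, followed by PPTS, should close the carbocycle and the lactone to the isoxazoline-bridged methylene lactone F7. TsOH·H2O in MeOH should then give the C8,C10-diol F8, and DCC/DMAP esterification with acid 29 returns to the route at compound 31.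

Step 12. π-Facial control relative to C8 and syn selectivity may erode in the aqueous metal-mediated allylation, and the lactol may dehydrate to a furan under the Lewis-acidic aqueous conditions. The fallback replaces the Barbier reaction by a thermal allylboration through a tight six-membered chair under neutral, anhydrous conditions. It sets out from Morita–Baylis–Hillman adduct 12. Acetylation (Ac2O, DMAP, pyridine) should give allylic acetate F9. SN2′ borylation with B2pin2, CuCl and KOAc in DMF should give allylboronate F10, expected with C8 cis to the boron-bearing CH2 group. Heating F10 with lactol 19 in toluene should give the syn adduct as its borate, which lactonises (PPTS if needed) and returns to the route at compound 21.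

Step 19. The newly freed β-hydroxy ketone may dehydrate or undergo retro-aldol ring opening at 75 °C, and the methylene lactone may suffer conjugate reduction. The fallback cleaves the N–O bond one stage earlier, at low temperature and before the Michael acceptor exists. It sets out from ester sulfone 30, isolated by omitting DBU in step 18. Samarium diiodide (SmI2) in THF at −78 °C followed by aqueous B(OH)3 should give the sulfone-masked β-hydroxy enone F11. DBU (1 equiv) in CH2Cl2 at −20 °C should then expel benzenesulfinate and return to the route at compound 33.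

Further compounds
F1 | step 16 | (2E)-2-[(tert-butyldiphenylsilyloxy)methyl]but-2-ene-1,4-diol | OC/C=C(/CO[Si](c1ccccc1)(c1ccccc1)C(C)(C)C)CO
F2 | step 16 | (2E)-2-[(tert-butyldiphenylsilyloxy)methyl]-4-(triethylsilyloxy)but-2-en-1-ol | CC[Si](CC)(CC)OC/C=C(/CO[Si](c1ccccc1)(c1ccccc1)C(C)(C)C)CO
F3 | step 16 | (2Z)-2-[(tert-butyldiphenylsilyloxy)methyl]-4-(triethylsilyloxy)but-2-enal | CC[Si](CC)(CC)OC/C=C(/CO[Si](c1ccccc1)(c1ccccc1)C(C)(C)C)C=O
F4 | step 16 | oxime of F3 (2E; oxime geometry not assigned) | CC[Si](CC)(CC)OC/C=C(/CO[Si](c1ccccc1)(c1ccccc1)C(C)(C)C)C=NO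
F5 | step 16 | acyclic isoxazoline from F4 and 13: C3=N–O–C1 ring on the former vinyl group, (Z)-bromomethyl enoate retained, C6–OTES | CC[Si](CC)(CC)OC/C=C(/CO[Si](c1ccccc1)(c1ccccc1)C(C)(C)C)C1=NO[C@H](C1)[C@@](C)(O[Si](CC)(CC)CC)C[C@@H](O[Si](C)(C)C(C)(C)C)/C=C(\CBr)C(=O)OC
F6 | step 16 | C6 aldehyde of F5 (CHO cis to the isoxazoline carbon C3) | O=C/C=C(/CO[Si](c1ccccc1)(c1ccccc1)C(C)(C)C)C1=NO[C@H](C1)[C@@](C)(O[Si](CC)(CC)CC)C[C@@H](O[Si](C)(C)C(C)(C)C)/C=C(\CBr)C(=O)OC
F7 | step 16 | isoxazoline-bridged α-methylene lactone with 8-OTBS, 10-OTES, 15-OTBDPS | C=C1C(=O)O[C@H]2/C=C(/CO[Si](c4ccccc4)(c4ccccc4)C(C)(C)C)C3=NO[C@H](C3)[C@@](C)(O[Si](CC)(CC)CC)C[C@@H](O[Si](C)(C)C(C)(C)C)[C@@H]12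
F8 | step 16 | 8,10-diol of F7 (15-OTBDPS retained) | C=C1C(=O)O[C@H]2/C=C(/CO[Si](c4ccccc4)(c4ccccc4)C(C)(C)C)C3=NO[C@H](C3)[C@@](C)(O)C[C@@H](O)[C@@H]12
F9 | step 12 | methyl (4R,6S)-3-acetoxy-4-(tert-butyldimethylsilyloxy)-6-methyl-2-methylidene-6-(triethylsilyloxy)oct-7-enoate | C=C[C@@](C)(O[Si](CC)(CC)CC)C[C@@H](O[Si](C)(C)C(C)(C)C)C(OC(C)=O)C(=C)C(=O)OC
F10 | step 12 | methyl (2E,4R,6S)-4-(tert-butyldimethylsilyloxy)-6-methyl-2-[(4,4,5,5-tetramethyl-1,3,2-dioxaborolan-2-yl)methyl]-6-(triethylsilyloxy)octa-2,7-dienoate | C=C[C@@](C)(O[Si](CC)(CC)CC)C[C@@H](O[Si](C)(C)C(C)(C)C)/C=C(\CB1OC(C)(C)C(C)(C)O1)C(=O)OC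
F11 | step 19 | sulfone-masked β-hydroxy enone: 15-O-TBDPS ether of the target with 11-(phenylsulfonylmethyl) in place of the methylene | O=S(=O)(c1ccccc1)CC1C(=O)O[C@H]2/C=C(/CO[Si](c3ccccc3)(c3ccccc3)C(C)(C)C)C(=O)C[C@@H](O)[C@@](C)(O)C[C@@H](OC(=O)[C@H](C)CC)[C@@H]12
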